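**Conventions.** Carbon atoms keep one set of numbers throughout: ring A is the cyclohexane C5–C10; ring B is the lactone (C6, C7, C11, C12 and the oxygen on C6); C1=C2 is the vinyl group on C10; C4 is the central carbon of the isopropenyl group on C5. "Lactone face" means the face of ring A that carries O6 and C11.

## Analysis of the target

Target 28 is an elemane-type lactone: a cyclohexane (ring A) cis-fused through C6–C7 to a γ-butyrolactone (ring B). Ring A carries methyl and vinyl on the quaternary C10, an isopropenyl group on C5 and an acetoxy group on C8; ring B carries methyl and angeloyloxy on the quaternary C11. There are six stereocentres (C5, C6, C7, C8, C10, C11; descriptors 5R,6S,7R,8S,10R,11S in this numbering). O6, C11 and the C10 vinyl lie on the lactone face; the C10 methyl, the isopropenyl group and the C8 acetoxy group lie on the other face. On ring B the angeloyloxy group is convex and the C11 methyl points over ring A. Sensitive groups are the angelate (Z to E isomerisation), the tertiary α-acyloxy lactone, the acid-labile isopropenyl group, and the 1,3-relationship of C8 to the acyloxy groups on C6 and C11, which makes a C8 ketone prone to β-elimination. The hard points are the all-carbon quaternary C10 next to C5, the cis fusion combined with a trans C5–C6 relationship, and C8, whose hydrogen sits on the hindered lactone face. The strategy rests on C5–C6: an isopropenyl-bearing carbon next to an oxygenated carbon is what an ene-type attack of a 2-methylprop-1-enyl group on a C6 oxocarbenium ion leaves behind, and that ion can be held inside ring B.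

## Retrosynthetic reasoning

**C8–O bond of 28, cut with inversion.** The C8 hydrogen of 28 lies on the concave lactone face, which is covered by C11 with its inward methyl, by O6 and by the C10 vinyl group. A reducing agent should therefore reach ketone 25 from the other side and give alcohol 26, with the hydroxyl on the lactone face. The C8–O bond is accordingly made last, by activating 26 (as 27) and displacing from the open face with the oxygen nucleophile that becomes the acetate. The easy trajectory is used twice, and acetate introduction and correction of C8 are one operation. Ketone 25 is the unmasked form of dithiane 24.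

**C11–O bonds of 24.** The ester bond is cut to tertiary alcohol 22, so the isomerisation-prone acyl group enters late and on a preformed alkoxide (23). It precedes dithiane removal because C11 then has no hydrogen left when ketone 25 is exposed. The C11–O bond of 22 is cut to enolate 21 of lactone 20; oxygen must enter on the convex face of ring B. This is placed after ring closure, because a quaternary C11 with its methyl turned toward ring A would obstruct the key transition state.

**C5–C6 bond of 20 (key disconnection).** Cutting here, rather than at a bond to the quaternary C10 or in ring B, removes ring A and two stereocentres at once and leaves an intact butanolide with an acyclic chain, 17. Forward, ionisation at C6 gives 18, C5 attacks, and cation 19 loses a methyl proton. One C–C bond completes the bicyclic core and generates the isopropenyl group; the reaction has to deliver the cis fusion and the C5 configuration.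

**C7–C8 and C11–CH3 bonds of 17.** These cuts lead to dithiane 14 (as carbanion 15), butenolide 6 and a one-carbon electrophile. The thioacetal makes C8 nucleophilic, so the chain is joined to the β-carbon of 6. The alkoxy group on the acetal carbon of 6 sends the carbanion to the opposite face and sets C7. Enolate 16 is then methylated anti to the new substituent, which leaves the C11 hydrogen on the side of C8 as the key step needs. Three contiguous centres of 17 derive from the single acetal centre of 6.

**Acetal 6.** It is cut at the exocyclic C–O bond to hydroxybutenolide 3 and auxiliary alcohol 4; 3 comes from acid 1 by photo-oxygenation. The acetal carbon must be S. The auxiliary is lost in step 9, so its handedness is free: with 4 the needed epimer 6 is the one expected to crystallise, while epimer 5 stays in solution and is re-equilibrated.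

**C10–C5 bond of the side chain.** Dithiane 14 is the thioacetal of acetal 13. In 13 the bond between C10 and the alkenyl carbon is cut in the SN2′ sense to allylic phosphate 11 and boronate 12. This one disconnection creates the quaternary centre and the vinyl group together, and catalyst control makes C10 independent of the auxiliary. Phosphate 11 comes from alcohol 10 and ester 9, which is assembled from ketone 7 and phosphonate 8. The E geometry of 9 matters because it is translated into the configuration of C10.

## Alternatives that were turned down

**Alternative 1:** Disconnection of C9–C10 and C7–C8 through bicyclo[2.2.2]octenone A1, in which C1 and C11 are tied as an etheno bridge. Forward, dienone A2 (a masked ortho-quinone from oxidative dearomatisation) takes up the electron-rich alkene A3 across C10 and C7 in a [4+2] cycloaddition.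
- For: two ring bonds, the quaternary C10 and oxygen at C5, C6 and C8 arise in one step from flat, cheap precursors. The bridge forces C1 and C11 onto the same face of ring A, which is the vinyl/C11 relationship of the target.
- Against: A1 is racemic. After bridge cleavage C11 is only a methyl ketone, so C12, the tertiary C11–O centre and the lactone remain to be built. C5 arrives at the ketone level and must become a CH bearing isopropenyl with control. C6 and C8 both need selective reductions, and C8 would pose the same facial problem as here.
- Comparison: ring assembly is faster than in the chosen route, and the vinyl/C11 relationship is fixed in one stroke rather than by two separate controlled steps. In its place the chosen route has the isopropenyl group, the complete lactone and a single enantiomer in hand at the key step, where A1 still needs a long series of redox and homologation steps.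

**Alternative 2:** Disconnection of C10–C1 and C5–C4, the bonds that hold the two alkenyl groups, formed together as a cyclobutane and released by fragmentation of a bicyclo[2.2.0]hexane. Forward, irradiation of enone A5 with cyclobutene ester A6 gives head-to-head adduct A4; heating cleaves C1–C4 and C2–C3 to divinyl ketone A7.
- For: C10 and C5 are made together from two simple rings. The C8 oxygen is carried from the start with the right configuration; on that point this route is stronger than the chosen one, which corrects C8 at the end.
- Against: nothing in A5 enforces head-to-head regiochemistry or the facial sense relative to the remote C8 substituent. The β-silyloxy ketone can eliminate. The cis-fused cyclobutane leaves the alkenyl groups cis in A7, so C5 must be epimerised. The fragmentation competes with a [3,3] shift toward a ten-membered ring. The acrylate needs three operations to become isopropenyl. C7 is a bare CH2, so the C7–C11 bond, C11, C12, the lactone and the centres C6, C7 and C11 all remain.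
- Comparison: the key step is shorter to reach, but most of the stereochemical work lies after it. The chosen route has ring B complete before ring A is closed and needs no oxidation-level changes at C4.

**Alternative 3:** Disconnection of C7–C11 in ring B, with ring A complete as cyclohexenol A10 and its bromoacetal A9. Forward, the C11 radical adds to C7 of the C7=C8 alkene in a five-membered exo closure, and the C8 radical is intercepted aerobically to give A8.
- For: the cis fusion is automatic. The C8 oxygen enters anti to the new ring, which is the configuration of the target, in the same step as the C–C bond; this is clearly stronger than the reduction–inversion pair of the chosen route. Neutral conditions suit the two terminal alkenes.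
- Against: the step builds only ring B. A10, with C5, C6 and the quaternary C10 in place, is the main stereochemical problem and has no short enantioselective access. Interception at C8 competes with simple reduction, and the C11 radical can also reach the isopropenyl group. The acetal must still be oxidised to the lactone, and C11 oxygenation and angeloylation remain as in the chosen route.
- Comparison: the chosen key step builds ring A and the C5/C6 pair from two small, separately made pieces and needs no preformed carbocycle; it pays for this with the late correction at C8.

Key step: step 9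

## Route

Step 1
Reactants: 1 furan-2-carboxylic acid
Product: 3 5-hydroxyfuran-2(5H)-one (racemic), via furan endoperoxide 2 (not isolated)
Conditions: O2, hν (visible), 5,10,15,20-tetraphenylporphyrin (cat.), CH2Cl2/MeOH, 0 °C
Reagents that add atoms: dioxygen, O=O
Why: Dye-sensitised photo-oxygenation: singlet oxygen adds across C2/C5 of the furan in a [4+2] sense and endoperoxide 2 fragments with loss of CO2 to the hydroxybutenolide.

Step 2
Reactants: 3 5-hydroxyfuran-2(5H)-one; 4 (+)-menthol
Product: 6 (5S)-5-{[(1S,2R,5S)-5-methyl-2-(propan-2-yl)cyclohexyl]oxy}furan-2(5H)-one, via 5R epimer 5 (not isolated)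
Conditions: camphorsulfonic acid (cat.), toluene, reflux (Dean–Stark); crystallisation from light petroleum; mother liquor re-equilibrated with the same acid and recrystallised
Reagents that add atoms: none
Why: Acid-catalysed acetalisation of the pseudo-acid; both C5 epimers form and interconvert through the ring oxocarbenium ion, and crystallisation of 6 should pull the equilibrium over (crystallisation-driven diastereomer transformation). Acetal 6 is the mirror image of the crystalline acetal of the laevorotatory menthyl series, so the same behaviour is expected.

Step 3
Reactants: 7 4,4-dimethoxybutan-2-one; 8 triethyl phosphonoacetate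
Product: 9 ethyl (E)-5,5-dimethoxy-3-methylpent-2-enoate
Conditions: NaH, THF, 0 °C to rt; minor Z isomer removed by chromatography
Reagents that add atoms: none
Why: Horner–Wadsworth–Emmons olefination of a methyl ketone, which favours the E ester; geometric purity is needed because the alkene geometry is translated into the configuration of C10 in step 6.

Step 4
Reactants: 9 ethyl (E)-5,5-dimethoxy-3-methylpent-2-enoate
Product: 10 (E)-5,5-dimethoxy-3-methylpent-2-en-1-ol
Conditions: i-Bu2AlH, CH2Cl2, −78 °C
Reagents that add atoms: none
Why: 1,2-Reduction of the conjugated ester to the allylic alcohol by an aluminium hydride; the dimethyl acetal is inert at this temperature.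

Step 5
Reactants: 10 (E)-5,5-dimethoxy-3-methylpent-2-en-1-ol
Product: 11 diethyl (E)-5,5-dimethoxy-3-methylpent-2-en-1-yl phosphate
Conditions: (EtO)2P(O)Cl, Et3N, 4-(dimethylamino)pyridine (cat.), CH2Cl2, 0 °C
Reagents that add atoms: diethyl chlorophosphate, CCOP(=O)(Cl)OCC
Why: Phosphorylation of the primary allylic alcohol gives the leaving group used in copper-catalysed allylic substitution.

Step 6
Reactants: 11 diethyl (E)-5,5-dimethoxy-3-methylpent-2-en-1-yl phosphate; 12 2-methylprop-1-enylboronic acid pinacol ester
Product: 13 (3R)-3-(2,2-dimethoxyethyl)-3,5-dimethylhexa-1,4-diene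
Conditions: CuCl (5 mol %), 2-[(4S,5S)-3-(2,6-diisopropylphenyl)-4,5-diphenyl-4,5-dihydroimidazol-3-ium-1-yl]benzenesulfonate (5.5 mol %; or its enantiomer, whichever delivers the R centre), NaOMe, THF, 60 °C
Reagents that add atoms: none
Why: NHC–copper-catalysed enantioselective allylic substitution: methoxide activates the boronate, the alkenyl group passes to copper and is delivered to the γ-carbon of the E phosphate in the SN2′ sense, creating the quaternary C10 together with the vinyl group. The ligand selects the alkene face; this reaction class is established for quaternary carbons bearing a vinyl and an alkenyl group.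

Step 7
Reactants: 13 (3R)-3-(2,2-dimethoxyethyl)-3,5-dimethylhexa-1,4-diene
Product: 14 2-[(2R)-2-ethenyl-2,4-dimethylpent-3-en-1-yl]-1,3-dithiane
Conditions: HS(CH2)3SH, BF3·OEt2, CH2Cl2, −20 °C
Reagents that add atoms: propane-1,3-dithiol, SCCCS
Why: Lewis-acid thioacetal exchange; the intermediate thionium ion has no favourable ring size for attack by either alkene, so the diene should survive at low temperature.

Step 8
Reactants: 14 2-[(2R)-2-ethenyl-2,4-dimethylpent-3-en-1-yl]-1,3-dithiane; 6 (5S)-menthyloxybutenolide
Product: 17 (3S,4S,5S)-4-{2-[(2R)-2-ethenyl-2,4-dimethylpent-3-en-1-yl]-1,3-dithian-2-yl}-3-methyl-5-{[(1S,2R,5S)-5-methyl-2-(propan-2-yl)cyclohexyl]oxy}oxolan-2-one, via 2-lithiodithiane 15 (not isolated), via lithium enolate 16 (not isolated)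
Conditions: n-BuLi, THF, −30 °C; DMPU, then 6, −78 °C; MeI, −78 to −30 °C
Reagents that add atoms: iodomethane, CI
Why: Corey–Seebach umpolung: carbanion 15 adds to the butenolide in the conjugate sense on the face opposite the menthyloxy group, which sets C7. Enolate 16 is then C-methylated anti to the new C7 substituent (tandem Michael addition–alkylation), which sets C11 with its hydrogen on the side of C8; any attack at the lactone carbonyl should be reversible and drain into the 1,4-adduct.

Step 9
Reactants: 17 all-trans menthyloxy butanolide
Product: 20 cis-fused dithiane lactone (ring A closed; C5 isopropenyl), via lactone oxocarbenium ion 18 (not isolated), via C4 tertiary cation 19 (not isolated)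
Conditions: TMSOTf, 2,6-di-tert-butyl-4-methylpyridine, CH2Cl2, −78 to −30 °C
Reagents that add atoms: none
Why: TMSOTf silylates the exocyclic menthyloxy oxygen and the acetal ionises to the acyloxy-stabilised oxocarbenium ion 18; the trisubstituted alkene attacks C6 through its less substituted carbon C5, the charge moves to the tertiary C4 (19), and the hindered pyridine removes a methyl proton, so the overall change is that of an ene reaction. The closest known reactions are acetal-initiated cation–olefin (Prins) cyclisations ended by proton loss and the Lewis-acid substitution of 5-alkoxybutanolides by π-nucleophiles. Ring A closes in a six-membered mode that is exo at the oxocarbenium (the C6–O bond stays outside the new ring) and uses the inner alkene carbon, leaving C4 exocyclic. C6 is controlled by the tether: the chain from C7 reaches only the face of the planar cation on which C8 sits, which gives the cis fusion. C5 is controlled by a chair transition state in which C11 is axial (the cation plane stands perpendicular to the forming ring), the C10 vinyl and the incoming C4 are equatorial and the C10 methyl is axial; this places the isopropenyl group trans to O6 and to the vinyl group. The step needs cleavage of the exocyclic rather than the ring C–O bond, attack by the 2-methylprop-1-enyl rather than the vinyl group, and proton loss from a methyl rather than from C5. These are secured by the better leaving ability of the silylated alkoxy group, the higher nucleophilicity of the trisubstituted alkene (the vinyl group could only give a primary cation or a seven-membered ring), the gem-dithio substitution at C8 that folds the chain (Thorpe–Ingold effect), the C11 hydrogen (not methyl) pointing over the forming ring, and a base too hindered to reach anything but the exposed methyl protons.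

Step 10
Reactants: 20 cis-fused dithiane lactone
Product: 22 C11 tertiary alcohol (hydroxyl convex; methyl concave), via potassium enolate 21 (not isolated)
Conditions: KN(SiMe3)2, THF, −78 to −40 °C; 2-(phenylsulfonyl)-3-phenyloxaziridine, −78 °C; aq NH4Cl at −78 °C
Reagents that add atoms: 2-(phenylsulfonyl)-3-phenyloxaziridine, O=S(=O)(c1ccccc1)N1OC1c1ccccc1
Why: Enolate hydroxylation with an N-sulfonyloxaziridine: the planar enolate 21 takes up oxygen on the convex face of ring B, away from ring A, so the hydroxyl ends cis to H7 and the methyl over ring A, as in the target. At −78 °C enolate oxidation should outrun oxidation of the dithiane sulfur.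

Step 11
Reactants: 22 C11 tertiary alcohol
Product: 24 C11 angelate, via lithium alkoxide 23 (not isolated)
Conditions: LiN(SiMe3)2, THF, −78 °C; angelic anhydride, −78 to 0 °C
Reagents that add atoms: angelic anhydride, C/C=C(/C)C(=O)OC(=O)/C(C)=C\C
Why: Acylation of a preformed alkoxide by the anhydride needs neither acid, heat nor a nucleophilic catalyst, which are the conditions under which angelates isomerise to tiglates, so the Z geometry should be retained.

Step 12
Reactants: 24 C11 angelate
Product: 25 C8 ketone
Conditions: PhI(OCOCF3)2, MeCN/H2O (9:1), 0 °C; NaHCO3 work-up; used at once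
Reagents that add atoms: water, O
Why: Oxidative dethioacetalisation: sulfur is oxidised far faster than the isolated alkenes and water delivers the carbonyl oxygen. The medium stays slightly acidic, so the β-acyloxy ketone is not exposed to base.

Step 13
Reactants: 25 C8 ketone
Product: 26 (8R)-alcohol (hydroxyl on the lactone face)
Conditions: NaBH4, CeCl3·7H2O, MeOH, −78 °C; AcOH quench
Reagents that add atoms: none
Why: Luche reduction: hydride should approach C8 from the convex face of the cis-fused bicycle (the face of H7), because the other face is covered by C11 with its inward methyl, by O6 and by the C10 vinyl group, so the hydroxyl is placed on the lactone face. CeCl3 keeps the medium non-basic, which suppresses β-elimination through the C7 enolate and acyl transfer from C12 to the new hydroxyl.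

Step 14
Reactants: 26 (8R)-alcohol
Product: 28 target (8S)-acetate, via C8 triflate 27 (not isolated)
Conditions: Tf2O, 2,6-lutidine, CH2Cl2, −40 °C; n-Bu4NOAc, −40 to 0 °C
Reagents that add atoms: tetrabutylammonium acetate, CC(=O)[O-].CCCC[N+](CCCC)(CCCC)CCCC
Why: Sulfonate displacement by a carboxylate with inversion: triflation is sterically undemanding, and acetate then attacks C8 in an SN2 reaction from the open convex face, which inverts C8 to the configuration of the target and installs the acetate in the same operation.

## Compound list

1 | furan-2-carboxylic acid | OC(=O)c1ccco1 | starting material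
2 | 2,3,7-trioxabicyclo[2.2.1]hept-5-ene-1-carboxylic acid (furan endoperoxide, racemic) | OC(=O)C12OOC(O1)C=C2 | intermediate
3 | 5-hydroxyfuran-2(5H)-one (racemic) | O=C1C=CC(O)O1 | intermediate
4 | (+)-menthol, (1S,2R,5S)-5-methyl-2-(propan-2-yl)cyclohexan-1-ol | CC(C)[C@H]1CC[C@H](C)C[C@@H]1O | starting material
5 | (5R)-5-{[(1S,2R,5S)-5-methyl-2-(propan-2-yl)cyclohexyl]oxy}furan-2(5H)-one | O=C1C=C[C@H](O[C@H]2C[C@@H](C)CC[C@@H]2C(C)C)O1 | intermediate
6 | (5S)-5-{[(1S,2R,5S)-5-methyl-2-(propan-2-yl)cyclohexyl]oxy}furan-2(5H)-one | O=C1C=C[C@@H](O[C@H]2C[C@@H](C)CC[C@@H]2C(C)C)O1 | intermediate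
7 | 4,4-dimethoxybutan-2-one | CC(=O)CC(OC)OC | starting material
8 | triethyl phosphonoacetate | CCOC(=O)CP(=O)(OCC)OCC | starting material
9 | ethyl (E)-5,5-dimethoxy-3-methylpent-2-enoate | CCOC(=O)/C=C(\C)CC(OC)OC | intermediate
10 | (E)-5,5-dimethoxy-3-methylpent-2-en-1-ol | OC/C=C(\C)CC(OC)OC | intermediate
11 | diethyl (E)-5,5-dimethoxy-3-methylpent-2-en-1-yl phosphate | CCOP(=O)(OCC)OC/C=C(\C)CC(OC)OC | intermediate
12 | 4,4,5,5-tetramethyl-2-(2-methylprop-1-en-1-yl)-1,3,2-dioxaborolane | CC(C)=CB1OC(C)(C)C(C)(C)O1 | starting material
13 | (3R)-3-(2,2-dimethoxyethyl)-3,5-dimethylhexa-1,4-diene | C=C[C@](C)(C=C(C)C)CC(OC)OC | intermediate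
14 | 2-[(2R)-2-ethenyl-2,4-dimethylpent-3-en-1-yl]-1,3-dithiane | C=C[C@](C)(C=C(C)C)CC1SCCCS1 | intermediate
15 | 2-lithio derivative of 14 | C=C[C@](C)(C=C(C)C)CC1([Li])SCCCS1 | intermediate
16 | lithium enolate of the conjugate adduct (C7 set, C11 trigonal) | C=C[C@](C)(C=C(C)C)CC1(SCCCS1)[C@@H]2[C@@H](O[C@H]3C[C@@H](C)CC[C@@H]3C(C)C)OC([O-])=C2.[Li+] | intermediate
17 | (3S,4S,5S)-4-{2-[(2R)-2-ethenyl-2,4-dimethylpent-3-en-1-yl]-1,3-dithian-2-yl}-3-methyl-5-{[(1S,2R,5S)-5-methyl-2-(propan-2-yl)cyclohexyl]oxy}oxolan-2-one (all-trans; key-step precursor) | C=C[C@](C)(C=C(C)C)CC1(SCCCS1)[C@@H]2[C@@H](O[C@H]3C[C@@H](C)CC[C@@H]3C(C)C)OC(=O)[C@H]2C | intermediate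
18 | lactone oxocarbenium triflate (17 without the menthyloxy group, C6=O+ in ring B) | C=C[C@](C)(C=C(C)C)CC1(SCCCS1)[C@@H]2C=[O+]C(=O)[C@H]2C.[O-]S(=O)(=O)C(F)(F)F | intermediate
19 | ring-closed tertiary C4 carbocation (triflate) | C=C[C@@]1(C)CC3(SCCCS3)[C@@H]2[C@@H](OC(=O)[C@H]2C)[C@@H]1[C+](C)C.[O-]S(=O)(=O)C(F)(F)F | intermediate
20 | (10R) cis-fused lactone: C8 1,3-dithiane; C5 isopropenyl trans to O6 and to the C10 vinyl; C11 hydrogen concave, methyl convex (key-step product) | C=C[C@@]1(C)CC3(SCCCS3)[C@@H]2[C@@H](OC(=O)[C@H]2C)[C@@H]1C(=C)C | intermediate
21 | potassium enolate of 20 | C=C[C@@]1(C)CC3(SCCCS3)[C@@H]2[C@@H](OC([O-])=C2C)[C@@H]1C(=C)C.[K+] | intermediate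
22 | C11 tertiary alcohol of 20 (hydroxyl convex, methyl concave) | C=C[C@@]1(C)CC3(SCCCS3)[C@@H]2[C@@H](OC(=O)[C@@]2(C)O)[C@@H]1C(=C)C | intermediate
23 | lithium alkoxide of 22 | C=C[C@@]1(C)CC3(SCCCS3)[C@@H]2[C@@H](OC(=O)[C@@]2(C)[O-])[C@@H]1C(=C)C.[Li+] | intermediate
24 | C11 (Z)-2-methylbut-2-enoate (angelate) of 22 | C=C[C@@]1(C)CC3(SCCCS3)[C@@H]2[C@@H](OC(=O)[C@@]2(C)OC(=O)/C(C)=C\C)[C@@H]1C(=C)C | intermediate
25 | C8 ketone (dithiane of 24 removed) | C=C[C@@]1(C)CC(=O)[C@@H]2[C@@H](OC(=O)[C@@]2(C)OC(=O)/C(C)=C\C)[C@@H]1C(=C)C | intermediate
26 | (8R)-alcohol, hydroxyl on the lactone face (C8 epimer of the deacetyl target) | C=C[C@@]1(C)C[C@@H](O)[C@@H]2[C@@H](OC(=O)[C@@]2(C)OC(=O)/C(C)=C\C)[C@@H]1C(=C)C | intermediate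
27 | C8 trifluoromethanesulfonate of 26 | C=C[C@@]1(C)C[C@@H](OS(=O)(=O)C(F)(F)F)[C@@H]2[C@@H](OC(=O)[C@@]2(C)OC(=O)/C(C)=C\C)[C@@H]1C(=C)C | intermediate
28 | CNP0140071.1, (5R,6S,7R,8S,10R,11S)-8-acetoxy-11-angeloyloxy-11,13-dihydroelema-1,3-dien-12,6-olide | C=C[C@@]1(C)C[C@H](OC(C)=O)[C@@H]2[C@@H](OC(=O)[C@@]2(C)OC(=O)/C(C)=C\C)[C@@H]1C(=C)C | target

## Step count and least certain steps

Total: 14 steps. Longest linear sequence: 12 steps (7 to 28 through steps 3–14); the butenolide branch (1 to 6) is 2 steps.

**Step 9 (key step).** Three things can go wrong. The silyl triflate may activate the lactone carbonyl, so that the ring C6–O bond breaks and the cation is no longer held in ring B, with loss of control over C6. The C4 cation may lose the C5 proton or be captured by sulfur or triflate, which moves or destroys the alkene. One dithiane sulfur is 1,3-diaxial to the C10 methyl in the chair, so closure may divert through a boat and erode selectivity at C5. The fallback is an intramolecular Hosomi–Sakurai closure and sets out from phosphate 11. Dimethyl[(E)-2-methyl-3-(trimethylsilyl)prop-1-enyl]alane F1, made in the flask from trimethyl(prop-2-ynyl)silane, AlMe3 and Cp2ZrCl2 (cat.), is coupled with 11 under the CuCl/imidazolinium conditions of step 6 to give allylsilane acetal F2. Thioacetal exchange as in step 7 gives dithiane F3, and lithiation, addition to 6 and methylation as in step 8 give butanolide F4. TMSOTf ionises F4 as in step 9; the allylsilane attacks C6 through C5 and the silyl group leaves, which fixes the alkene position and provides a stronger π-nucleophile. The closure comes back to the route at 20.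

**Step 13.** The facial selectivity may be lower than expected or reversed, because ring A could react through a conformer whose axial C10 methyl shields the open face. The ketone may also suffer β-elimination of the C11 acyloxy group or of the lactone oxygen through the C7 enol, and the new hydroxyl, cis to C12, may undergo acyl transfer. The fallback sets out from 25: if hydride enters from the lactone face, the product is the (8S)-alcohol F5, which is acetylated directly (Ac2O, 4-(dimethylamino)pyridine, pyridine) and joins the route at 28, bypassing step 14. A mixture of 26 and F5 would be separated and each epimer sent down its own path.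

**Step 14.** Elimination may compete with substitution: the triflate has anti-periplanar hydrogens on C7 and C9 and is strained, and ionisation with rearrangement is also possible. The fallback sets out from 26 and changes the activation to a Mitsunobu reaction with a more acidic pronucleophile (PPh3, diisopropyl azodicarboxylate, chloroacetic acid), which gives the inverted chloroacetate F6. Thiourea removes the chloroacetyl group selectively to give alcohol F5, and acetylation returns to the route at 28.

**Step 11.** The tertiary alkoxide is shielded by the quaternary C11, so acylation may be slow, and forcing it invites Z to E isomerisation of the acyl donor. The fallback sets out from 22 (through 23) and builds the alkene on the substrate. Acylation with 2-[bis(2,2,2-trifluoroethoxy)phosphoryl]propanoyl chloride, a donor that cannot isomerise and so tolerates forcing, gives phosphonate ester F7. A Still–Gennari olefination (KN(SiMe3)2, 18-crown-6, acetaldehyde, −78 °C) then forms the Z alkene and returns to the route at 24.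

**Step 10.** The C11 hydrogen points to the concave side next to the dithiane, so deprotonation by a bulky amide may be slow, and the oxaziridine may oxidise sulfur. The fallback sets out from 20 and uses autoxidation under equilibrating enolisation (KOt-Bu, O2, P(OEt)3, THF/t-BuOH, −20 °C). Dioxygen is captured on the convex face to give hydroperoxide F8, which the phosphite reduces in the flask, returning to the route at 22; dioxygen leaves the dithiane untouched.

**Step 8.** The bulky carbanion may add slowly or deprotonate the acetal carbon of 6, and the congested enolate may methylate slowly or on oxygen. The fallback sets out from 14 (through 15) and 4 and puts the methyl group into the acceptor. 3-Methylfuran-2-carboxylic acid is photo-oxygenated as in step 1 to 5-hydroxy-3-methylfuran-2(5H)-one F9, which is acetalised with 4 as in step 2 to the (5S)-menthyloxy-3-methylbutenolide F10. Addition of 15 to F10, protonation of the enolate and equilibration at C11 with DBU lead back to the route at 17.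

## Further compounds

F1 | step 9 | dimethyl[(E)-2-methyl-3-(trimethylsilyl)prop-1-en-1-yl]alane | C[Al](C)/C=C(\C)C[Si](C)(C)C
F2 | step 9 | (3R,4E)-3-(2,2-dimethoxyethyl)-3,5-dimethyl-6-(trimethylsilyl)hexa-1,4-diene | C=C[C@](C)(/C=C(\C)C[Si](C)(C)C)CC(OC)OC
F3 | step 9 | 2-[(2R,3E)-2-ethenyl-2,4-dimethyl-5-(trimethylsilyl)pent-3-en-1-yl]-1,3-dithiane | C=C[C@](C)(/C=C(\C)C[Si](C)(C)C)CC1SCCCS1
F4 | step 9 | allylsilane analogue of 17 (all-trans menthyloxy butanolide) | C=C[C@](C)(/C=C(\C)C[Si](C)(C)C)CC1(SCCCS1)[C@@H]2[C@@H](O[C@H]3C[C@@H](C)CC[C@@H]3C(C)C)OC(=O)[C@H]2C
F5 | step 13 | (8S)-alcohol, hydroxyl on the face opposite the lactone (deacetyl target) | C=C[C@@]1(C)C[C@H](O)[C@@H]2[C@@H](OC(=O)[C@@]2(C)OC(=O)/C(C)=C\C)[C@@H]1C(=C)C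
F6 | step 14 | (8S)-chloroacetate | C=C[C@@]1(C)C[C@H](OC(=O)CCl)[C@@H]2[C@@H](OC(=O)[C@@]2(C)OC(=O)/C(C)=C\C)[C@@H]1C(=C)C
F7 | step 11 | C11 2-[bis(2,2,2-trifluoroethoxy)phosphoryl]propanoate of 22 | C=C[C@@]1(C)CC3(SCCCS3)[C@@H]2[C@@H](OC(=O)[C@@]2(C)OC(=O)C(C)P(=O)(OCC(F)(F)F)OCC(F)(F)F)[C@@H]1C(=C)C
F8 | step 10 | C11 hydroperoxide of 20 (convex) | C=C[C@@]1(C)CC3(SCCCS3)[C@@H]2[C@@H](OC(=O)[C@@]2(C)OO)[C@@H]1C(=C)C
F9 | step 8 | 5-hydroxy-3-methylfuran-2(5H)-one (racemic) | CC1=CC(O)OC1=O
F10 | step 8 | (5S)-3-methyl-5-{[(1S,2R,5S)-5-methyl-2-(propan-2-yl)cyclohexyl]oxy}furan-2(5H)-one | CC1=C[C@@H](O[C@H]2C[C@@H](C)CC[C@@H]2C(C)C)OC1=O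
A1 | alternative 1 | bicyclo[2.2.2]octenone cycloadduct (bridgehead C10 methyl, C8 diethyl ketal, C5 dimethyl ketal, C6 ketone, C1=C11 bridge) | C[C@@]12CC(OCC)(OCC)[C@@H](C(C)=C1)C(=O)C2(OC)OC
A2 | alternative 1 | 6,6-dimethoxy-3,5-dimethylcyclohexa-2,4-dien-1-one | COC1(OC)C(C)=CC(C)=CC1=O
A3 | alternative 1 | 1,1-diethoxyethene | C=C(OCC)OCC
A4 | alternative 2 | head-to-head cis-anti-cis photoadduct (bicyclo[2.2.0]hexane fused to the silyloxycyclohexanone) | O=C1C[C@@H](O[Si](C)(C)C(C)(C)C)C[C@]2(C)[C@H]3CC[C@@]3(C(=O)OC)[C@H]12
A5 | alternative 2 | (5S)-5-[(tert-butyldimethylsilyl)oxy]-3-methylcyclohex-2-en-1-one | O=C1C[C@@H](O[Si](C)(C)C(C)(C)C)CC(C)=C1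
A6 | alternative 2 | methyl cyclobut-1-ene-1-carboxylate | COC(=O)C1=CCC1
A7 | alternative 2 | divinyl ketone from fragmentation of A4 (C10 vinyl and C5 acrylate cis) | O=C1C[C@@H](O[Si](C)(C)C(C)(C)C)C[C@](C)(C=C)[C@@H]1C(=C)C(=O)OC
A8 | alternative 3 | cis-fused 2-ethoxy-3-methyl bicyclic acetal with C8 hydroxyl trans to C11 (acetal carbon as mixture) | C=C[C@@]1(C)C[C@H](O)[C@@H]2[C@@H](OC(OCC)[C@H]2C)[C@@H]1C(=C)C
A9 | alternative 3 | bromoacetal of the cyclohexenol (acetal and CHBr carbons as mixtures) | C=C[C@@]1(C)CC=C[C@@H](OC(OCC)C(C)Br)[C@@H]1C(=C)C
A10 | alternative 3 | cyclohex-2-enol with C5 isopropenyl, C6 hydroxyl and C10 methyl/vinyl in place | C=C[C@@]1(C)CC=C[C@@H](O)[C@@H]1C(=C)C
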